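**Retrosynthetic overview**
- Late stage: the spiro-epoxide comes from a C4=C15 exo-methylene (peracid, convex face), the enal from a C14 alcohol, and the C1–O–C5 tetrahydropyran from transannular reductive etherification of a C5 ketone by the C1 oxygen of a ten-membered carbocycle.
- Key disconnection: a [7+3] chromium relay annulation makes C5–C6 and C8–C9 in one flask from an acyclic C1–C5/C9–C10 iodo-enal (2-alkylacrolein at C5, vinyl iodide at C9) and a C6–C7–C8 lactone aldehyde.
- Enabling feature: C6 and C8 are both γ to the lactone carbonyl C12 across C7, so the C8 aldehyde can be stored as a menthyl pseudo-ester (5-alkoxy-γ-lactone) and set free only when the new C6 alkoxide takes over the lactone. The C4=C15 methylene beside the O-bearing C5 is the trace of a γ-silyloxyallylchromium made from the enal.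
- Ring order: γ-lactone (moved to O6) and ten-membered carbocycle in the key step, then the tetrahydropyran, then the epoxide.
- Stereocontrol: C7 from the menthyloxyfuranone auxiliary, C6 by Felkin–Anh addition, C1 by Corey–Bakshi–Shibata reduction, C5 and C4 from the bicyclic shape, C8 in the ring closure.

Key step: step 11

Remark: atoms are numbered as in a germacranolide (C1, C5 ether carbons; C4/C15 epoxide; C6 lactone carbinol; C7 ring fusion; C8 ester carbinol; C9=C10; C11–C13 methylene lactone; C14 formyl), and the C5 carbinol made in step 11 is drawn as the anti isomer although either epimer serves, because step 15 erases it.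

**Fragment A (steps 1–7)**

Step 1
Reactants: 1 hex-5-enal
Product: 2 rac-oct-7-en-1-yn-3-ol
Conditions: HC≡CMgBr, THF, 0 °C; aq. NH4Cl
Reagents that add atoms: ethynylmagnesium bromide, C#C[Mg]Br
Why: Grignard 1,2-addition to the aldehyde gives the propargylic alcohol; the carbinol centre is racemic and is erased in step 2.

Step 2
Reactants: 2 rac-oct-7-en-1-yn-3-ol
Product: 3 oct-7-en-1-yn-3-one
Conditions: activated MnO2 (excess), CH2Cl2, rt
Reagents that add atoms: none
Why: MnO2 oxidation of a propargylic alcohol should give the ynone and leave the remote terminal alkene untouched.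

Step 3
Reactants: 3 oct-7-en-1-yn-3-one
Product: 4 (Z)-2-(hydroxymethyl)-1-iodoocta-1,7-dien-3-one
Conditions: MgI2, paraformaldehyde, CH2Cl2, 0 °C to rt
Reagents that add atoms: magnesium iodide, [Mg+2].[I-].[I-]; formaldehyde (as paraformaldehyde), C=O
Why: β-iodo Morita–Baylis–Hillman (iodo-aldol) reaction: iodide adds to the ynone, the magnesium β-iodoallenolate is trapped by formaldehyde at the α-carbon, and the kinetic (Z)-isomer with iodine cis to the acyl carbon (C9 cis to C1, as the ring alkene needs) is expected.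

Step 4
Reactants: 4 (Z)-2-(hydroxymethyl)-1-iodoocta-1,7-dien-3-one
Product: 5 (3R,Z)-2-(iodomethylidene)oct-7-ene-1,3-diol
Conditions: (S)-2-methyl-CBS-oxazaborolidine (cat.), BH3·SMe2 (excess), THF, −30 °C; MeOH
Reagents that add atoms: none
Why: Corey–Bakshi–Shibata 1,2-reduction of the enone, with the branched alkenyl group as the large substituent, should set the (R)-carbinol that becomes C1.

Step 5
Reactants: 5 (3R,Z)-2-(iodomethylidene)oct-7-ene-1,3-diol
Product: 6 bis(tert-butyldimethylsilyl) ether of 5
Conditions: TBSOTf, 2,6-lutidine, CH2Cl2, −78 to 0 °C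
Reagents that add atoms: tert-butyldimethylsilyl triflate, CC(C)(C)[Si](C)(C)OS(=O)(=O)C(F)(F)F
Why: Standard silylation protects the C1 and C14 oxygens; no stereocentre is touched.

Step 6
Reactants: 6 bis(tert-butyldimethylsilyl) ether of 5
Product: 7 (5R,6Z)-bis-silyloxy iodoheptenal
Conditions: OsO4 (cat.), NaIO4, 2,6-lutidine, dioxane–H2O, rt
Reagents that add atoms: sodium periodate, [Na+].[O-]I(=O)(=O)=O
Why: Lemieux–Johnson cleavage: the monosubstituted terminal alkene should be dihydroxylated much faster than the hindered, iodine-deactivated trisubstituted alkene, and periodate cleaves the diol to the C5 aldehyde.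

Step 7
Reactants: 7 (5R,6Z)-bis-silyloxy iodoheptenal
Product: 8 (5R,6Z)-bis-silyloxy-7-iodo-2-methylidenehept-6-enal (fragment A)
Conditions: 37% aq. HCHO, pyrrolidine (cat.), propionic acid (cat.), iPrOH, 45 °C
Reagents that add atoms: formaldehyde, C=O
Why: Amine-catalysed Mannich condensation/elimination (α-methylenation of an aldehyde) installs C15 and gives the 2-alkylacrolein; the vinyl iodide and silyl ethers are inert.

**Fragment B (steps 8–10)**

Step 8
Reactants: 9 (5R)-5-[(1R,2S,5R)-menthyloxy]furan-2(5H)-one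
Product: 10 (4S,5R)-4-(1,3-dioxolan-2-yl)-5-menthyloxydihydrofuranone
Conditions: 1,3-dioxolane (solvent), benzophenone (cat.), hν (350 nm), rt
Reagents that add atoms: 1,3-dioxolane, C1COCO1
Why: Sensitised radical conjugate addition of the 1,3-dioxolan-2-yl radical to the butenolide should occur anti to the menthyloxy group, setting C7 and bringing in C6 as a masked formyl group.

Step 9
Reactants: 10 (4S,5R)-4-(1,3-dioxolan-2-yl)-5-menthyloxydihydrofuranone
Product: 11 (3S,4S,5R)-3-[(dimethylamino)methyl] lactone
Conditions: LiN(iPr)2, THF, −78 °C; Me2N=CH2+ I− (Eschenmoser's salt), −78 to 0 °C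
Reagents that add atoms: N,N-dimethylmethyleneiminium iodide, C=[N+](C)C.[I-]
Why: Mannich alkylation of the lactone enolate anti to the C4 substituent introduces C13 as a masked α-methylene group; the enolate has no β-leaving group.

Step 10
Reactants: 11 (3S,4S,5R)-3-[(dimethylamino)methyl] lactone
Product: 12 (2R,3S,4S)-4-[(dimethylamino)methyl]-2-menthyloxy-5-oxotetrahydrofuran-3-carbaldehyde (fragment B)
Conditions: 1 M HCl, THF, 0 °C to rt; NaHCO3 to pH 8
Reagents that add atoms: water, O
Why: Acid hydrolysis of the dioxolane (a dialkyl acetal) should be much faster than that of the acyl-substituted menthyl acetal, so only the C6 aldehyde is released.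

**Union and endgame (steps 11–19)**

Step 11
Reactants: 8 iodo-enal (fragment A); 12 formyl pseudo-ester (fragment B)
Product: 15 macrocyclic C8 alcohol, via pinacol adduct 13 (not isolated), via seco-aldehyde 14 (not isolated)
Conditions: CrCl2 (8 equiv), Et3SiCl (1.1 equiv), THF–DMF, 0 °C, slow addition of 8 to 12; then NiCl2 (5 mol %), DMF, 0.005 M, rt to 40 °C; pH 7 buffer
Reagents that add atoms: chlorotriethylsilane, CC[Si](Cl)(CC)CC
Why: Proposed new method: CrCl2 with Et3SiCl reduces the 2-alkylacrolein of 8 to a γ-silyloxyallyl trivalent-chromium species that adds through its oxygen-bearing carbon C5 to the only free formyl group of 12 (C6) and leaves the C4=C15 exo-methylene, the closest known reaction type being the chromium-mediated cross-pinacol coupling of enals with aldehydes. The new C6 chromium alkoxide then attacks the pseudo-ester carbonyl C12 (5-exo-trig acyl transfer, the known transposition of a γ-lactone between two γ-oxygens), which closes the 6,12-lactone, expels the C8 hemiacetal and so sets free menthol and the C8 aldehyde only after the first C–C bond exists. NiCl2 then converts the vinyl iodide into a vinylchromium that adds to this aldehyde in an intramolecular Nozaki–Hiyama–Kishi reaction (10-exo-trig closure of the carbocycle). C6 is set by Felkin–Anh addition anti to the C7–C8 bond of 12; C7 comes from 12 and, being α to the released aldehyde, can relax to the trans-lactone; C5 arises from the chair Zimmerman–Traxler transition state but is erased in step 15; C8 is set by the conformation of the closing ring, which is the least secure element. The step needs an unambiguous pairing of two nucleophiles with two aldehydes, and this is secured because the second aldehyde stays masked as the C8 menthyl pseudo-ester until the C6 alkoxide exists and because the vinyl iodide is inert to CrCl2 until NiCl2 is added.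

Step 12
Reactants: 15 macrocyclic C8 alcohol
Product: 16 C8 methacrylate
Conditions: methacrylic anhydride, Et3N, DMAP (cat.), CH2Cl2, 0 °C to rt
Reagents that add atoms: methacrylic anhydride, C=C(C)C(=O)OC(=O)C(C)=C
Why: DMAP-catalysed acylation of the allylic C8 alcohol installs the ester and blocks any later lactone migration from O6 to O8.

Step 13
Reactants: 16 C8 methacrylate
Product: 18 α-methylene lactone, via ammonium iodide 17 (not isolated)
Conditions: MeI (excess), MeCN, rt; then aq. NaHCO3, EtOAc, rt
Reagents that add atoms: none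
Why: Quaternisation of the Mannich base and E1cB loss of trimethylamine (the second half of the classical α-methylenation of lactones) should unveil the C11=C13 methylene under conditions the methacrylate tolerates.

Step 14
Reactants: 18 α-methylene lactone
Product: 19 C5 allylic alcohol
Conditions: PPTS (cat.), MeOH–CH2Cl2, 0 °C
Reagents that add atoms: none
Why: Acid-catalysed methanolysis should remove the secondary triethylsilyl ether selectively beside the more robust tert-butyldimethylsilyl ethers.

Step 15
Reactants: 19 C5 allylic alcohol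
Product: 20 C5 ketone
Conditions: Dess–Martin periodinane, CH2Cl2, 0 °C to rt
Reagents that add atoms: none
Why: Dess–Martin oxidation under neutral conditions gives the α-methylene ketone and removes the C5 stereocentre, so the diastereoselectivity of step 11 at C5 does not matter.

Step 16
Reactants: 20 C5 ketone
Product: 21 1,5-bridged ether (C14 silyl ether)
Conditions: Et3SiH (3 equiv), BiBr3 (10 mol %), MeCN, 0 °C to rt
Reagents that add atoms: none
Why: Reductive etherification of a δ-silyloxy ketone: the C1 silyl ether oxygen adds transannularly to the activated C5 carbonyl (6-exo-trig), and the bridgehead oxocarbenium ion is reduced by the silane from its only open face, so C5 is set cis to the existing C1 centre and the tetrahydropyran is closed.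

Step 17
Reactants: 21 1,5-bridged ether (C14 silyl ether)
Product: 22 C14 allylic alcohol
Conditions: HF·pyridine, pyridine, THF, 0 °C to rt
Reagents that add atoms: none
Why: Fluoride cleavage of the primary silyl ether; esters, ether bridge and both exo-methylene groups are stable to buffered HF.

Step 18
Reactants: 22 C14 allylic alcohol
Product: 23 C14 enal
Conditions: activated MnO2 (excess), CH2Cl2, rt
Reagents that add atoms: none
Why: MnO2 oxidation of the primary allylic alcohol gives the enal and at the same time deactivates the C9=C10 alkene toward the next step.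

Step 19
Reactants: 23 C14 enal
Product: 24 CNP0257628.1 (target)
Conditions: mCPBA (1.2 equiv), CH2Cl2, pH 7 phosphate buffer, 0 °C
Reagents that add atoms: 3-chloroperbenzoic acid, OOC(=O)c1cccc(Cl)c1
Why: Prilezhaev epoxidation: only the 1,1-disubstituted C4=C15 alkene is electron-rich, and the peracid should approach from the convex face opposite the axial C5–C6 bond, placing the epoxide oxygen trans to C6 (4R).

**Compound list**
1 | hex-5-enal | C=CCCCC=O | starting material
2 | rac-oct-7-en-1-yn-3-ol | C=CCCCC(O)C#C | intermediate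
3 | oct-7-en-1-yn-3-one | C=CCCCC(=O)C#C | intermediate
4 | (Z)-2-(hydroxymethyl)-1-iodoocta-1,7-dien-3-one | I/C=C(/CO)C(=O)CCCC=C | intermediate
5 | (3R,Z)-2-(iodomethylidene)oct-7-ene-1,3-diol | I/C=C(/CO)[C@H](O)CCCC=C | intermediate
6 | (3R,Z)-1,3-bis(tert-butyldimethylsilyloxy)-2-(iodomethylidene)oct-7-ene | I/C=C(/CO[Si](C)(C)C(C)(C)C)[C@H](O[Si](C)(C)C(C)(C)C)CCCC=C | intermediate
7 | (5R,6Z)-5-(tert-butyldimethylsilyloxy)-6-[(tert-butyldimethylsilyloxy)methyl]-7-iodohept-6-enal | I/C=C(/CO[Si](C)(C)C(C)(C)C)[C@H](O[Si](C)(C)C(C)(C)C)CCCC=O | intermediate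
8 | (5R,6Z)-5-(tert-butyldimethylsilyloxy)-6-[(tert-butyldimethylsilyloxy)methyl]-7-iodo-2-methylidenehept-6-enal (fragment A) | I/C=C(/CO[Si](C)(C)C(C)(C)C)[C@H](O[Si](C)(C)C(C)(C)C)CCC(=C)C=O | intermediate
9 | (5R)-5-[(1R,2S,5R)-menthyloxy]furan-2(5H)-one | O=C1C=C[C@H](O[C@@H]2C[C@H](C)CC[C@H]2C(C)C)O1 | starting material
10 | (4S,5R)-4-(1,3-dioxolan-2-yl)-5-[(1R,2S,5R)-menthyloxy]dihydrofuran-2(3H)-one | O=C1C[C@@H](C2OCCO2)[C@H](O[C@@H]2C[C@H](C)CC[C@H]2C(C)C)O1 | intermediate
11 | (3S,4S,5R)-3-[(dimethylamino)methyl]-4-(1,3-dioxolan-2-yl)-5-[(1R,2S,5R)-menthyloxy]dihydrofuran-2(3H)-one | O=C1[C@H](CN(C)C)[C@@H](C2OCCO2)[C@H](O[C@@H]2C[C@H](C)CC[C@H]2C(C)C)O1 | intermediate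
12 | (2R,3S,4S)-4-[(dimethylamino)methyl]-2-[(1R,2S,5R)-menthyloxy]-5-oxotetrahydrofuran-3-carbaldehyde (fragment B) | O=C1[C@H](CN(C)C)[C@@H](C=O)[C@H](O[C@@H]2C[C@H](C)CC[C@H]2C(C)C)O1 | intermediate
13 | pinacol adduct (1R,5R,6S; lactone centres as in 12): C5 triethylsilyl ether, C6 carbinol (chromium alkoxide in the flask), C8 menthyl pseudo-ester intact | I/C=C(/CO[Si](C)(C)C(C)(C)C)[C@H](O[Si](C)(C)C(C)(C)C)CCC(=C)[C@@H](O[Si](CC)(CC)CC)[C@@H](O)[C@H]1[C@H](O[C@@H]2C[C@H](C)CC[C@H]2C(C)C)OC(=O)[C@@H]1CN(C)C | intermediate (not isolated)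
14 | seco-aldehyde (1R,5R,6S,7S,11S): 6,12-γ-lactone with free C8 formyl group and C9 vinyl iodide | I/C=C(/CO[Si](C)(C)C(C)(C)C)[C@H](O[Si](C)(C)C(C)(C)C)CCC(=C)[C@@H](O[Si](CC)(CC)CC)[C@H]1OC(=O)[C@H](CN(C)C)[C@@H]1C=O | intermediate (not isolated)
15 | (1R,5R,6S,7R,8R,11S,9Z)-1,14-bis(tert-butyldimethylsilyloxy)-13-(dimethylamino)-8-hydroxy-5-(triethylsilyloxy)germacra-4(15),9-dien-12,6-olide | O[C@@H]1/C=C(/CO[Si](C)(C)C(C)(C)C)[C@H](O[Si](C)(C)C(C)(C)C)CCC(=C)[C@@H](O[Si](CC)(CC)CC)[C@H]2OC(=O)[C@H](CN(C)C)[C@@H]21 | intermediate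
16 | 8-O-(2-methylprop-2-enoyl) derivative of 15 | C=C(C)C(=O)O[C@@H]1/C=C(/CO[Si](C)(C)C(C)(C)C)[C@H](O[Si](C)(C)C(C)(C)C)CCC(=C)[C@@H](O[Si](CC)(CC)CC)[C@H]2OC(=O)[C@H](CN(C)C)[C@@H]21 | intermediate
17 | 13-(trimethylammonio) iodide of 16 | C=C(C)C(=O)O[C@@H]1/C=C(/CO[Si](C)(C)C(C)(C)C)[C@H](O[Si](C)(C)C(C)(C)C)CCC(=C)[C@@H](O[Si](CC)(CC)CC)[C@H]2OC(=O)[C@H](C[N+](C)(C)C)[C@@H]21.[I-] | intermediate (not isolated)
18 | (1R,5R,6S,7R,8R,9Z)-1,14-bis(tert-butyldimethylsilyloxy)-8-(methacryloyloxy)-5-(triethylsilyloxy)germacra-4(15),9,11(13)-trien-12,6-olide | C=C(C)C(=O)O[C@@H]1/C=C(/CO[Si](C)(C)C(C)(C)C)[C@H](O[Si](C)(C)C(C)(C)C)CCC(=C)[C@@H](O[Si](CC)(CC)CC)[C@H]2OC(=O)C(=C)[C@@H]21 | intermediate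
19 | (1R,5R,6S,7R,8R,9Z)-1,14-bis(tert-butyldimethylsilyloxy)-5-hydroxy-8-(methacryloyloxy)germacra-4(15),9,11(13)-trien-12,6-olide | C=C(C)C(=O)O[C@@H]1/C=C(/CO[Si](C)(C)C(C)(C)C)[C@H](O[Si](C)(C)C(C)(C)C)CCC(=C)[C@@H](O)[C@H]2OC(=O)C(=C)[C@@H]21 | intermediate
20 | (1R,6S,7R,8R,9Z)-1,14-bis(tert-butyldimethylsilyloxy)-8-(methacryloyloxy)-5-oxogermacra-4(15),9,11(13)-trien-12,6-olide | C=C(C)C(=O)O[C@@H]1/C=C(/CO[Si](C)(C)C(C)(C)C)[C@H](O[Si](C)(C)C(C)(C)C)CCC(=C)C(=O)[C@H]2OC(=O)C(=C)[C@@H]21 | intermediate
21 | (1R,5S,6S,7R,8R,9Z)-14-(tert-butyldimethylsilyloxy)-1,5-epoxy-8-(methacryloyloxy)germacra-4(15),9,11(13)-trien-12,6-olide | C=C(C)C(=O)O[C@@H]1/C=C(/CO[Si](C)(C)C(C)(C)C)[C@H]2CCC(=C)[C@H](O2)[C@H]2OC(=O)C(=C)[C@@H]21 | intermediate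
22 | (1R,5S,6S,7R,8R,9Z)-1,5-epoxy-14-hydroxy-8-(methacryloyloxy)germacra-4(15),9,11(13)-trien-12,6-olide | C=C(C)C(=O)O[C@@H]1/C=C(/CO)[C@H]2CCC(=C)[C@H](O2)[C@H]2OC(=O)C(=C)[C@@H]21 | intermediate
23 | (1R,5S,6S,7R,8R,9E)-1,5-epoxy-8-(methacryloyloxy)-14-oxogermacra-4(15),9,11(13)-trien-12,6-olide | C=C(C)C(=O)O[C@@H]1/C=C(/C=O)[C@H]2CCC(=C)[C@H](O2)[C@H]2OC(=O)C(=C)[C@@H]21 | intermediate
24 | CNP0257628.1, (1R,4R,5R,6S,7R,8R,9E)-1,5:4,15-diepoxy-8-(methacryloyloxy)-14-oxogermacra-9,11(13)-dien-12,6-olide | C=C(C)C(=O)O[C@@H]1/C=C(/C=O)[C@H]2CC[C@@]3(CO3)[C@H](O2)[C@H]2OC(=O)C(=C)[C@@H]21 | target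

**Step count and risks**

Total step count: 19 (7 for fragment A, 3 for fragment B, 9 from the union). Longest linear sequence: 16 (steps 1–7, then 11–19).

Steps most likely to fail:

1. Step 11 (proposed new method). The C6 alkoxide may stay bound to trivalent chromium or be silylated, so that the lactone transposition stalls; the vinylchromium may add before the relay and give the wrong pairing; the ring closure may show poor facial selectivity at C8; intermolecular oligomerisation may compete. The fallback decouples the cascade into known reactions. It sets out from 8 and 12: the chromium cross-pinacol is run alone (CrCl2, Et3SiCl, no nickel salt) and the pinacol adduct 13 is isolated. Catalytic DBU in CH2Cl2 then transposes the lactone with loss of menthol to give seco-aldehyde 14, and a separate Nozaki–Hiyama–Kishi macrocyclisation (CrCl2, catalytic NiCl2, DMSO, high dilution) gives 15. If the ring closure delivers the C8 epimer of 15 F1 instead, a Mitsunobu esterification with methacrylic acid (PPh3, DIAD) inverts C8 and returns to the route at 16.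

2. Step 16. Hydride may be delivered to C15 (1,4) through the conjugated oxocarbenium ion, the C1 oxygen may close onto C15 by oxa-Michael addition instead of onto the carbonyl, or the primary silyl ether may be lost. The fallback replaces the redox approach by a displacement and sets out from 19: mesylation (MsCl, Et3N, −20 °C) gives the C5 allylic mesylate F2. HF·pyridine then removes both silyl ethers, and the freed C1 hydroxyl displaces the mesylate transannularly with inversion, which converts the anti C5 centre of 19 into the target configuration and returns to the route at 22. This fallback relies on 19 being the anti epimer.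

3. Step 3. The iodo-aldol may give a poor Z/E ratio or low conversion with formaldehyde. The fallback sets out from 3: Noyori transfer hydrogenation (RuCl[(R,R)-TsDPEN](p-cymene), HCO2H/Et3N) gives (R)-oct-7-en-1-yn-3-ol F3. Copper-catalysed anti-carbomagnesiation of this propargylic alcohol with (isopropoxydimethylsilyl)methylmagnesium chloride (CuI), then iodination with I2, gives the (E)-vinyl iodide silane F4. Tamao oxidation (KF, KHCO3, H2O2) returns to the route at 5, bypassing 4.

Further compounds
F1 | step 11 | C8 epimer of 15, (1R,5R,6S,7R,8S,11S,9Z) | O[C@H]1/C=C(/CO[Si](C)(C)C(C)(C)C)[C@H](O[Si](C)(C)C(C)(C)C)CCC(=C)[C@@H](O[Si](CC)(CC)CC)[C@H]2OC(=O)[C@H](CN(C)C)[C@@H]21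
F2 | step 16 | C5 methanesulfonate of 19 | C=C(C)C(=O)O[C@@H]1/C=C(/CO[Si](C)(C)C(C)(C)C)[C@H](O[Si](C)(C)C(C)(C)C)CCC(=C)[C@@H](OS(C)(=O)=O)[C@H]2OC(=O)C(=C)[C@@H]21
F3 | step 3 | (R)-oct-7-en-1-yn-3-ol | C#C[C@H](O)CCCC=C
F4 | step 3 | (3R,E)-1-iodo-2-{[isopropoxy(dimethyl)silyl]methyl}octa-1,7-dien-3-ol | I/C=C(/C[Si](C)(C)OC(C)C)[C@H](O)CCCC=C
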